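**Plan**
- Retrosynthesis: the C4 ketal and the 7-O-methoxymethyl ether are unmasked last. Before that, ring A is cut at O1–C8a and at C8–CH2 (prenyl) in one operation, leading back to a C8a–C8 aryne and a tert-prenyl ether on the C2 oxygen. The O–CMe2 ether bond, the ketal and the C2–C3 aldol bond are then cut to give a ring A enol silane and a ring B aldehyde.
- Enabling feature: O1 on C8a and the prenyl CH2 on the neighbouring C8, beside the C7 oxygen, form the ortho O/C pair that addition of an allyl ether across a 3-alkoxyaryne leaves behind.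
- Forward order: the ring B chromene aldehyde (propargyl Claisen cascade) and the ring A 2-silylaryl triflate are made separately, joined by an aldol reaction (C2–C3), etherified and ketalised. Ring C is closed last, in the aryne step, which also places the C8 prenyl group.
- Stereochemistry: the only stereocentre, C2 (S), is set by a catalyst-controlled Mukaiyama aldol addition to the Si face of the aldehyde. It is carried through because no later step breaks a bond to C2.

Key step: step 12

Assumption: the sense of induction in step 7 is assigned by analogy with simple aromatic aldehydes; if the first run shows the opposite sense, the mirror-image catalyst is used.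

**Route**

Step 1
Reactants: 1 para-hydroxybenzaldehyde (4-hydroxybenzaldehyde); 2 prenyl bromide (1-bromo-3-methylbut-2-ene)
Product: 3 ortho-prenyl phenol 4-hydroxy-3-(3-methylbut-2-en-1-yl)benzaldehyde
Conditions: 10% aq. KOH, rt
Reagents that add atoms: none
Why: In water the phenoxide oxygen is strongly solvated, so the ambident anion is alkylated partly at the ortho carbon (phenoxide C-allylation), a known if moderately selective entry to this mono-prenyl phenol, which is separated from the O-prenyl ether.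

Step 2
Reactants: 3 ortho-prenyl phenol; 4 tertiary propargyl chloride 3-chloro-3-methylbut-1-yne
Product: 5 aryl propargyl ether 3-(3-methylbut-2-en-1-yl)-4-[(2-methylbut-3-yn-2-yl)oxy]benzaldehyde
Conditions: DBU, CuCl2 (1 mol%), MeCN, 0 °C
Reagents that add atoms: none
Why: Copper-catalysed propargylic substitution of the tertiary chloride by the phenoxide, through a copper acetylide, is the standard way to aryl 1,1-dimethylpropargyl ethers and works well with electron-poor phenols.

Step 3
Reactants: 5 aryl propargyl ether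
Product: 7 ring B aldehyde 2,2-dimethyl-8-(3-methylbut-2-en-1-yl)-2H-chromene-6-carbaldehyde, via allenylphenol 6 (not isolated)
Conditions: PhNEt2, 185 °C
Reagents that add atoms: none
Why: An aryl propargyl ether Claisen rearrangement to the only free ortho position gives allenylphenol 6, which by 1,5-hydrogen shift and oxa-6π electrocyclisation closes the 2,2-dimethylchromene, a standard thermal cascade.

Step 4
Reactants: 8 2-bromoresorcinol (2-bromobenzene-1,3-diol)
Product: 9 bromoketone 1-(3-bromo-2,4-dihydroxyphenyl)ethanone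
Conditions: AcOH, BF3·OEt2 (as medium), 90 °C; aq. NaOAc
Reagents that add atoms: acetic acid, CC(=O)O
Why: Friedel–Crafts acylation of the resorcinol (Nencki-type) takes place ortho to one hydroxyl and para to the other, and since C4 and C6 of 2-bromoresorcinol are equivalent a single acetophenone is expected.

Step 5
Reactants: 9 bromoketone
Product: 10 mono-ether 1-[3-bromo-2-hydroxy-4-(methoxymethoxy)phenyl]ethanone
Conditions: MOMCl, i-Pr2NEt, CH2Cl2, 0 °C
Reagents that add atoms: chloromethyl methyl ether, COCCl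
Why: The 2-hydroxyl is held in a hydrogen bond to the carbonyl, so Williamson-type alkylation with the chloromethyl ether should occur selectively at the more acidic free 4-hydroxyl.

Step 6
Reactants: 10 mono-ether
Product: 13 enol silane triflate 3-(methoxymethoxy)-2-(trimethylsilyl)-6-{1-[(trimethylsilyl)oxy]ethenyl}phenyl trifluoromethanesulfonate, via bis-silyl ether 11 (not isolated), via lithium phenoxide 12 (not isolated)
Conditions: LiN(i-Pr)2 (2.2 equiv), THF, −78 °C, then TMSCl; volatiles removed, pentane filtration; n-BuLi, THF, −78 °C; then Tf2O, −78 °C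
Reagents that add atoms: chlorotrimethylsilane, C[Si](C)(C)Cl; trifluoromethanesulfonic anhydride, O=S(=O)(OS(=O)(=O)C(F)(F)F)C(F)(F)F
Why: Double deprotonation and O-silylation mask the ketone as an enol silane that n-BuLi does not attack at −78 °C, so bromine–lithium exchange can trigger the 1,3 oxygen-to-carbon silyl shift (retro-Brook rearrangement) and the released phenoxide 12 is triflated, the standard entry to 2-silylaryl triflates, while the enol silane is kept for the next step.

Step 7
Reactants: 13 enol silane triflate; 7 ring B aldehyde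
Product: 15 aldol 6-{(3S)-3-[2,2-dimethyl-8-(3-methylbut-2-en-1-yl)-2H-chromen-6-yl]-3-hydroxypropanoyl}-3-(methoxymethoxy)-2-(trimethylsilyl)phenyl trifluoromethanesulfonate, via trichlorosilyl aldolate 14 (not isolated)
Conditions: SiCl4, (S,S)-bisphosphoramide catalyst (binaphthyl-2,2'-diamine phosphoramide dimer joined by a pentane-1,5-diyl linker, 5 mol%), i-Pr2NEt (10 mol%), CH2Cl2, −78 °C; aq. NaHCO3
Reagents that add atoms: none
Why: In this Lewis-base-catalysed, SiCl4-mediated Mukaiyama aldol addition the chiral bisphosphoramide-bound trichlorosilyl cation activates the aldehyde and blocks one face, so the enol silane should add to the Si face and set C2 as S, and bicarbonate work-up frees the aldol from silyl ether 14.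

Step 8
Reactants: 16 tertiary propargyl alcohol 2-methylbut-3-yn-2-ol
Product: 17 imidate 2-methylbut-3-yn-2-yl 2,2,2-trichloroacetimidate
Conditions: Cl3CCN, DBU (10 mol%), CH2Cl2, 0 °C
Reagents that add atoms: trichloroacetonitrile, N#CC(Cl)(Cl)Cl
Why: Base-catalysed addition of the tertiary alcohol to trichloroacetonitrile gives the imidate (imidate formation), and the propargylic imidate, unlike an allylic one, cannot undergo a [3,3] Overman rearrangement.

Step 9
Reactants: 15 aldol; 17 imidate
Product: 18 propargyl ether ketone 6-{(3S)-3-[2,2-dimethyl-8-(3-methylbut-2-en-1-yl)-2H-chromen-6-yl]-3-[(2-methylbut-3-yn-2-yl)oxy]propanoyl}-3-(methoxymethoxy)-2-(trimethylsilyl)phenyl trifluoromethanesulfonate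
Conditions: BF3·OEt2 (10 mol%), cyclohexane/CH2Cl2 2:1, 0 °C
Reagents that add atoms: none
Why: Acid-catalysed trichloroacetimidate etherification delivers the tertiary propargylic group to the hydroxyl under base-free conditions that avoid retro-aldol cleavage, and since the C2–O bond is not touched the S configuration is kept.

Step 10
Reactants: 18 propargyl ether ketone
Product: 19 propargyl ether ketal 6-(2-{(2S)-2-[2,2-dimethyl-8-(3-methylbut-2-en-1-yl)-2H-chromen-6-yl]-2-[(2-methylbut-3-yn-2-yl)oxy]ethyl}-1,3-dioxolan-2-yl)-3-(methoxymethoxy)-2-(trimethylsilyl)phenyl trifluoromethanesulfonate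
Conditions: TMSOCH2CH2OTMS, TMSOTf (10 mol%), CH2Cl2, −78 to −20 °C; pyridine
Reagents that add atoms: 1,2-bis(trimethylsilyloxy)ethane, C[Si](C)(C)OCCO[Si](C)(C)C
Why: Noyori ketalisation (bis-silyl glycol, catalytic TMSOTf, low temperature) turns the β-alkoxy aryl ketone into its dioxolane under aprotic conditions, driven by formation of hexamethyldisiloxane, so that C3 can no longer enolise in the fluoride step.

Step 11
Reactants: 19 propargyl ether ketal
Product: 20 aryne precursor 6-(2-{(2S)-2-[2,2-dimethyl-8-(3-methylbut-2-en-1-yl)-2H-chromen-6-yl]-2-[(2-methylbut-3-en-2-yl)oxy]ethyl}-1,3-dioxolan-2-yl)-3-(methoxymethoxy)-2-(trimethylsilyl)phenyl trifluoromethanesulfonate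
Conditions: H2 (1 atm), Pd/CaCO3 poisoned with Pb(OAc)2 (Lindlar catalyst), quinoline, EtOAc, rt
Reagents that add atoms: none
Why: Lindlar semihydrogenation of the terminal alkyne should stop at the vinyl group, the poisoned catalyst leaving the trisubstituted and chromene double bonds, the aryl triflate and the aryl silane untouched.

Step 12
Reactants: 20 aryne precursor
Product: 23 protected flavanone (2S)-2-[2,2-dimethyl-8-(3-methylbut-2-en-1-yl)-2H-chromen-6-yl]-7-(methoxymethoxy)-8-(3-methylbut-2-en-1-yl)spiro[chromane-4,2'-[1,3]dioxolane], via aryne 21 (not isolated), via oxonium zwitterion 22 (not isolated)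
Conditions: Bu4N[Ph3SiF2] (TBAT, 2 equiv), toluene (0.005 M), 50 °C
Reagents that add atoms: none
Why: Proposed new method: fluoride strikes the C8 silicon and expels the C8a triflate to give aryne 21, whose in-plane π bond is attacked at C8a by the tethered ether oxygen in a 6-exo-dig closure that makes O1–C8a and ring C and leaves an sp2 carbanion at C8 (oxonium zwitterion 22). In 22 the C8 lone pair, the O1–CMe2 σ bond and the vinyl π bond form a six-membered chair-like array, so a charge-annihilating [3,3] shift of Claisen type should form C8–CH2 and deliver the 1,1-dimethylallyl group as a linear prenyl group. The closest known reactions are the aryne aza-Claisen rearrangement of tertiary allylamines and the capture of arynes by ether oxygens. No stereocentre is created, and C2 keeps its S configuration because the C2–O1 bond is never broken. The step needs attack at C8a and not at C8, which is secured by the three-atom tether from C4a (attack at C8 would require a seven-membered ring spanning the triple bond) and by the C7 alkoxy group, which polarises a 3-alkoxyaryne so that the nucleophile adds meta to oxygen and the carbanion sits ortho to it. It also needs the [3,3] shift to outrun proton transfer to C8 with loss of isoprene, which is why a fluoride source in toluene (no acidic C–H solvent), high dilution and a non-enolisable ketal are chosen.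

Step 13
Reactants: 23 protected flavanone
Product: 24 target (2S)-2-[2,2-dimethyl-8-(3-methylbut-2-en-1-yl)-2H-chromen-6-yl]-7-hydroxy-8-(3-methylbut-2-en-1-yl)-2,3-dihydro-4H-chromen-4-one
Conditions: 2 M aq. HCl/MeOH/THF, 40 °C
Reagents that add atoms: water, O
Why: Acetal hydrolysis under mild aqueous acid should remove the dioxolane and the methoxymethyl ether in one operation, conditions of a kind routinely applied to prenylated flavanones, with time and temperature kept low to avoid cyclisation of the ortho-prenyl phenol or ring-opening at C2.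

**Compound list**

1 | 4-hydroxybenzaldehyde | O=Cc1ccc(O)cc1 | starting material
2 | prenyl bromide (1-bromo-3-methylbut-2-ene) | CC(C)=CCBr | starting material
3 | 4-hydroxy-3-(3-methylbut-2-en-1-yl)benzaldehyde | O=Cc1ccc(O)c(CC=C(C)C)c1 | intermediate
4 | 3-chloro-3-methylbut-1-yne | C#CC(C)(C)Cl | starting material
5 | 3-(3-methylbut-2-en-1-yl)-4-[(2-methylbut-3-yn-2-yl)oxy]benzaldehyde | O=Cc1ccc(OC(C)(C)C#C)c(CC=C(C)C)c1 | intermediate
6 | 4-hydroxy-3-(3-methylbuta-1,2-dien-1-yl)-5-(3-methylbut-2-en-1-yl)benzaldehyde | O=Cc1cc(CC=C(C)C)c(O)c(C=C=C(C)C)c1 | intermediate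
7 | 2,2-dimethyl-8-(3-methylbut-2-en-1-yl)-2H-chromene-6-carbaldehyde | O=Cc1cc(CC=C(C)C)c2OC(C)(C)C=Cc2c1 | intermediate
8 | 2-bromoresorcinol (2-bromobenzene-1,3-diol) | Oc1cccc(O)c1Br | starting material
9 | 1-(3-bromo-2,4-dihydroxyphenyl)ethanone | CC(=O)c1ccc(O)c(Br)c1O | intermediate
10 | 1-[3-bromo-2-hydroxy-4-(methoxymethoxy)phenyl]ethanone | CC(=O)c1ccc(OCOC)c(Br)c1O | intermediate
11 | [2-bromo-3-(methoxymethoxy)-6-{1-[(trimethylsilyl)oxy]ethenyl}phenoxy]trimethylsilane | C=C(O[Si](C)(C)C)c1ccc(OCOC)c(Br)c1O[Si](C)(C)C | intermediate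
12 | lithium 3-(methoxymethoxy)-2-(trimethylsilyl)-6-{1-[(trimethylsilyl)oxy]ethenyl}phenolate | C=C(O[Si](C)(C)C)c1ccc(OCOC)c([Si](C)(C)C)c1[O-].[Li+] | intermediate
13 | 3-(methoxymethoxy)-2-(trimethylsilyl)-6-{1-[(trimethylsilyl)oxy]ethenyl}phenyl trifluoromethanesulfonate | C=C(O[Si](C)(C)C)c1ccc(OCOC)c([Si](C)(C)C)c1OS(=O)(=O)C(F)(F)F | intermediate
14 | O-trichlorosilyl ether of aldol 15 (3S) | O=C(C[C@H](O[Si](Cl)(Cl)Cl)c1cc(CC=C(C)C)c2OC(C)(C)C=Cc2c1)c1ccc(OCOC)c([Si](C)(C)C)c1OS(=O)(=O)C(F)(F)F | intermediate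
15 | 6-{(3S)-3-[2,2-dimethyl-8-(3-methylbut-2-en-1-yl)-2H-chromen-6-yl]-3-hydroxypropanoyl}-3-(methoxymethoxy)-2-(trimethylsilyl)phenyl trifluoromethanesulfonate | O=C(C[C@H](O)c1cc(CC=C(C)C)c2OC(C)(C)C=Cc2c1)c1ccc(OCOC)c([Si](C)(C)C)c1OS(=O)(=O)C(F)(F)F | intermediate
16 | 2-methylbut-3-yn-2-ol | C#CC(C)(C)O | starting material
17 | 2-methylbut-3-yn-2-yl 2,2,2-trichloroacetimidate | C#CC(C)(C)OC(=N)C(Cl)(Cl)Cl | intermediate
18 | 6-{(3S)-3-[2,2-dimethyl-8-(3-methylbut-2-en-1-yl)-2H-chromen-6-yl]-3-[(2-methylbut-3-yn-2-yl)oxy]propanoyl}-3-(methoxymethoxy)-2-(trimethylsilyl)phenyl trifluoromethanesulfonate | O=C(C[C@H](OC(C)(C)C#C)c1cc(CC=C(C)C)c2OC(C)(C)C=Cc2c1)c1ccc(OCOC)c([Si](C)(C)C)c1OS(=O)(=O)C(F)(F)F | intermediate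
19 | 6-(2-{(2S)-2-[2,2-dimethyl-8-(3-methylbut-2-en-1-yl)-2H-chromen-6-yl]-2-[(2-methylbut-3-yn-2-yl)oxy]ethyl}-1,3-dioxolan-2-yl)-3-(methoxymethoxy)-2-(trimethylsilyl)phenyl trifluoromethanesulfonate | C[Si](C)(C)c1c(OCOC)ccc(C2(C[C@@H](c3cc(CC=C(C)C)c4OC(C)(C)C=Cc4c3)OC(C)(C)C#C)OCCO2)c1OS(=O)(=O)C(F)(F)F | intermediate
20 | 6-(2-{(2S)-2-[2,2-dimethyl-8-(3-methylbut-2-en-1-yl)-2H-chromen-6-yl]-2-[(2-methylbut-3-en-2-yl)oxy]ethyl}-1,3-dioxolan-2-yl)-3-(methoxymethoxy)-2-(trimethylsilyl)phenyl trifluoromethanesulfonate | C[Si](C)(C)c1c(OCOC)ccc(C2(C[C@@H](c3cc(CC=C(C)C)c4OC(C)(C)C=Cc4c3)OC(C)(C)C=C)OCCO2)c1OS(=O)(=O)C(F)(F)F | intermediate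
21 | 2-[2,3-didehydro-4-(methoxymethoxy)phenyl]-2-{(2S)-2-[2,2-dimethyl-8-(3-methylbut-2-en-1-yl)-2H-chromen-6-yl]-2-[(2-methylbut-3-en-2-yl)oxy]ethyl}-1,3-dioxolane (C8a–C8 aryne) | COCOC1=CC=C(C#C1)C1(C[C@@H](c2cc(CC=C(C)C)c3OC(C)(C)C=Cc3c2)OC(C)(C)C=C)OCCO1 | intermediate
22 | (2S)-2-[2,2-dimethyl-8-(3-methylbut-2-en-1-yl)-2H-chromen-6-yl]-7-(methoxymethoxy)-1-(2-methylbut-3-en-2-yl)spiro[chroman-1-ium-4,2'-[1,3]dioxolan]-8-ide (oxonium zwitterion) | C12(OCCO1)C[C@@H](c3cc(CC=C(C)C)c4OC(C)(C)C=Cc4c3)[O+](C(C)(C)C=C)c1c2ccc(OCOC)[c-]1 | intermediate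
23 | (2S)-2-[2,2-dimethyl-8-(3-methylbut-2-en-1-yl)-2H-chromen-6-yl]-7-(methoxymethoxy)-8-(3-methylbut-2-en-1-yl)spiro[chromane-4,2'-[1,3]dioxolane] | C12(OCCO1)C[C@@H](c3cc(CC=C(C)C)c4OC(C)(C)C=Cc4c3)Oc1c2ccc(OCOC)c1CC=C(C)C | intermediate
24 | (2S)-2-[2,2-dimethyl-8-(3-methylbut-2-en-1-yl)-2H-chromen-6-yl]-7-hydroxy-8-(3-methylbut-2-en-1-yl)-2,3-dihydro-4H-chromen-4-one | CC(C)=CCc1cc([C@@H]2CC(=O)c3ccc(O)c(CC=C(C)C)c3O2)cc2c1OC(C)(C)C=C2 | target

**Step count and risks**

Total step count: 13. Longest linear sequence: 9 steps (steps 4, 5, 6, 7, 9, 10, 11, 12, 13 from 2-bromoresorcinol; the ring B branch through steps 1, 2, 3 is equally long).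

Steps most likely to fail:

First, step 12, the step that goes beyond known chemistry. The hindered ether oxygen may be too slow to intercept the aryne before it is consumed intermolecularly. The zwitterion may also lose its tertiary allyl group, by proton transfer to the C8 carbanion or by ionisation, faster than the [3,3] shift. The fallback uses known chemistry, sets out from 10 and rejoins the route at 24:
- Stille coupling of 10 with tributyl(3-methylbut-2-en-1-yl)stannane (Pd(PPh3)4, DMF, 100 °C) places the prenyl group on the future C8 and gives 1-[2-hydroxy-4-(methoxymethoxy)-3-(3-methylbut-2-en-1-yl)phenyl]ethanone F1.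
- LiN(i-Pr)2 and TMSCl convert it into the bis-silylated enol silane trimethyl[3-(methoxymethoxy)-2-(3-methylbut-2-en-1-yl)-6-{1-[(trimethylsilyl)oxy]ethenyl}phenoxy]silane F2.
- The Mukaiyama aldol of step 7 with aldehyde 7, run with the (R,R) catalyst, should give, after loss of the aryl silyl ether on work-up, (3R)-3-[2,2-dimethyl-8-(3-methylbut-2-en-1-yl)-2H-chromen-6-yl]-3-hydroxy-1-[2-hydroxy-4-(methoxymethoxy)-3-(3-methylbut-2-en-1-yl)phenyl]propan-1-one F3.
- Mitsunobu cyclisation (PPh3, DIAD, THF, 0 °C) closes O1–C2 with inversion to (2S)-2-[2,2-dimethyl-8-(3-methylbut-2-en-1-yl)-2H-chromen-6-yl]-7-(methoxymethoxy)-8-(3-methylbut-2-en-1-yl)-2,3-dihydro-4H-chromen-4-one F4.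
- The acid treatment of step 13 then removes the methoxymethyl ether and gives 24.

Second, step 9. The electron-rich benzylic carbinol may ionise or the aldol may dehydrate under the Lewis acid, or the hindered hydroxyl may fail to capture the tertiary propargylic cation. The fallback sets out from 15 and rejoins at 20, bypassing 18 and 19:
- Hydroalkoxylation of 3-methylbuta-1,2-diene with a monovalent gold catalyst ((IPr)AuCl with AgOTf, IPr being 1,3-bis(2,6-diisopropylphenyl)imidazol-2-ylidene; DMF as additive; rt) adds the O–H bond across the allene at its disubstituted terminus. This should give directly the tert-prenyl ether 6-{(3S)-3-[2,2-dimethyl-8-(3-methylbut-2-en-1-yl)-2H-chromen-6-yl]-3-[(2-methylbut-3-en-2-yl)oxy]propanoyl}-3-(methoxymethoxy)-2-(trimethylsilyl)phenyl trifluoromethanesulfonate F5.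
- Ketalisation under the conditions of step 10 then leads to 20.

Third, step 6. n-BuLi may attack silicon of the enol silane or of the aryl silyl ether (desilylation without migration), or the anhydride may triflate the enol ether in competition with the phenoxide. The fallback carries the carbonyl through the metalation at the alcohol oxidation level; it sets out from 10 and rejoins at 13:
- NaBH4 in MeOH reduces 10 to 2-bromo-6-(1-hydroxyethyl)-3-(methoxymethoxy)phenol F6 (racemic).
- Hexamethyldisilazane silylates both hydroxyls to give [2-bromo-3-(methoxymethoxy)-6-{1-[(trimethylsilyl)oxy]ethyl}phenoxy]trimethylsilane F7.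
- n-BuLi and then Tf2O at −78 °C effect the retro-Brook rearrangement and triflation to 3-(methoxymethoxy)-2-(trimethylsilyl)-6-{1-[(trimethylsilyl)oxy]ethyl}phenyl trifluoromethanesulfonate F8.
- Citric acid in MeOH removes the alkyl silyl ether to give 6-(1-hydroxyethyl)-3-(methoxymethoxy)-2-(trimethylsilyl)phenyl trifluoromethanesulfonate F9.
- Dess–Martin oxidation gives 6-acetyl-3-(methoxymethoxy)-2-(trimethylsilyl)phenyl trifluoromethanesulfonate F10.
- LiN(i-Pr)2 and TMSCl at −78 °C give 13.

Further compounds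
F1 | step 12 | 1-[2-hydroxy-4-(methoxymethoxy)-3-(3-methylbut-2-en-1-yl)phenyl]ethanone | CC(=O)c1ccc(OCOC)c(CC=C(C)C)c1O
F2 | step 12 | trimethyl[3-(methoxymethoxy)-2-(3-methylbut-2-en-1-yl)-6-{1-[(trimethylsilyl)oxy]ethenyl}phenoxy]silane | C=C(O[Si](C)(C)C)c1ccc(OCOC)c(CC=C(C)C)c1O[Si](C)(C)C
F3 | step 12 | (3R)-3-[2,2-dimethyl-8-(3-methylbut-2-en-1-yl)-2H-chromen-6-yl]-3-hydroxy-1-[2-hydroxy-4-(methoxymethoxy)-3-(3-methylbut-2-en-1-yl)phenyl]propan-1-one | O=C(C[C@@H](O)c1cc(CC=C(C)C)c2OC(C)(C)C=Cc2c1)c1ccc(OCOC)c(CC=C(C)C)c1O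
F4 | step 12 | (2S)-2-[2,2-dimethyl-8-(3-methylbut-2-en-1-yl)-2H-chromen-6-yl]-7-(methoxymethoxy)-8-(3-methylbut-2-en-1-yl)-2,3-dihydro-4H-chromen-4-one | O=C1C[C@@H](c2cc(CC=C(C)C)c3OC(C)(C)C=Cc3c2)Oc2c1ccc(OCOC)c2CC=C(C)C
F5 | step 9 | 6-{(3S)-3-[2,2-dimethyl-8-(3-methylbut-2-en-1-yl)-2H-chromen-6-yl]-3-[(2-methylbut-3-en-2-yl)oxy]propanoyl}-3-(methoxymethoxy)-2-(trimethylsilyl)phenyl trifluoromethanesulfonate | O=C(C[C@H](OC(C)(C)C=C)c1cc(CC=C(C)C)c2OC(C)(C)C=Cc2c1)c1ccc(OCOC)c([Si](C)(C)C)c1OS(=O)(=O)C(F)(F)F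
F6 | step 6 | 2-bromo-6-(1-hydroxyethyl)-3-(methoxymethoxy)phenol (racemic) | CC(O)c1ccc(OCOC)c(Br)c1O
F7 | step 6 | [2-bromo-3-(methoxymethoxy)-6-{1-[(trimethylsilyl)oxy]ethyl}phenoxy]trimethylsilane (racemic) | CC(O[Si](C)(C)C)c1ccc(OCOC)c(Br)c1O[Si](C)(C)C
F8 | step 6 | 3-(methoxymethoxy)-2-(trimethylsilyl)-6-{1-[(trimethylsilyl)oxy]ethyl}phenyl trifluoromethanesulfonate (racemic) | CC(O[Si](C)(C)C)c1ccc(OCOC)c([Si](C)(C)C)c1OS(=O)(=O)C(F)(F)F
F9 | step 6 | 6-(1-hydroxyethyl)-3-(methoxymethoxy)-2-(trimethylsilyl)phenyl trifluoromethanesulfonate (racemic) | CC(O)c1ccc(OCOC)c([Si](C)(C)C)c1OS(=O)(=O)C(F)(F)F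
F10 | step 6 | 6-acetyl-3-(methoxymethoxy)-2-(trimethylsilyl)phenyl trifluoromethanesulfonate | CC(=O)c1ccc(OCOC)c([Si](C)(C)C)c1OS(=O)(=O)C(F)(F)F
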